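The pyranone ring (O1–C2–C3–C4–C4a–C8a) is traced back to the furanone ring of a benzofuran-3(2H)-one, which lacks C3. The ring oxygen is fixed first on the unique phenol of a symmetric 3,5-dialkoxy-4-methylphenol, so that methyl ends at C6 without regioisomers. The key step is a Saegusa–Ito-type oxidative ring expansion: Fe(III) fragments the bond shared by the cyclopropane and the five-membered ring of a silyloxycyclopropa[b]benzofuran, which inserts the cyclopropane CH2 as C3 and gives the 4H-chromen-4-one; it exploits the oxygen at C2 (radical stabilisation) and the latent C4 carbonyl. C2 is then set by Rh-catalysed asymmetric aryl addition, and the C8 prenyl group by a late O-to-C Claisen shift.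

Key step: step 7

Remark: C2 is the only stereocentre; (2S) corresponds to aryl delivery to the Re face of C2 of the chromenone (priorities O1 > C3 > H), and the ligand antipode in step 8 is chosen accordingly.

Step 1
Reactants: 1 2-methylresorcinol
Product: 2 1,3-bis(methoxymethoxy)-2-methylbenzene
Conditions: MOMCl (2.5 equiv), i-Pr2NEt, CH2Cl2, 0 °C → rt
Reagents that add atoms: chloromethyl methyl ether, COCCl
Why: Williamson-type O-alkylation of both phenols gives base-stable, acid-labile acetals that tolerate the organometallic steps and are removed under mild acid before the prenyl group is introduced.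

Step 2
Reactants: 2 1,3-bis(methoxymethoxy)-2-methylbenzene
Product: 4 3,5-bis(methoxymethoxy)-4-methylphenol, via arylboronic pinacol ester 3 (not isolated)
Conditions: [Ir(OMe)(cod)]2 (1.5 mol%), dtbpy (3 mol%), B2pin2 (1.0 equiv), THF, 80 °C; then aq. H2O2, NaOH, 0 °C → rt
Reagents that add atoms: hydrogen peroxide, OO; bis(pinacolato)diboron, CC1(C)OB(OC1(C)C)B1OC(C)(C)C(C)(C)O1 (boron of intermediate 3 only)
Why: Sterically governed Ir-catalysed aromatic C–H borylation should select C5, the only C–H without an ortho substituent, and oxidation of the C–B bond gives the symmetric phenol whose oxygen becomes O1 (para to the methyl group).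

Step 3
Reactants: 4 3,5-bis(methoxymethoxy)-4-methylphenol
Product: 5 2-bromo-3,5-bis(methoxymethoxy)-4-methylphenol
Conditions: NBS (1.0 equiv), CH2Cl2, −78 → −20 °C
Reagents that add atoms: N-bromosuccinimide, O=C1CCC(=O)N1Br
Why: Electrophilic aromatic bromination can only occur ortho to the free hydroxyl (para is blocked by methyl), and the two ortho positions are equivalent, so one monobromide should form.

Step 4
Reactants: 5 2-bromo-3,5-bis(methoxymethoxy)-4-methylphenol; 6 2-chloro-N-methoxy-N-methylacetamide
Product: 8 4,6-bis(methoxymethoxy)-5-methyl-1-benzofuran-3(2H)-one, via aryl chloromethyl ketone 7 (not isolated)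
Conditions: n-BuLi (2.2 equiv), THF, −78 °C; 6, −78 → 0 °C; aq. NH4Cl; then K2CO3, acetone, rt
Reagents that add atoms: none
Why: Deprotonation and bromine–lithium exchange give the ortho-lithiated phenoxide, which is acylated by the Weinreb amide (stable chelate, no over-addition); the released phenol then closes the furanone by intramolecular Williamson etherification (5-exo-tet), which fixes O1 next to the remaining aromatic C–H.

Step 5
Reactants: 8 4,6-bis(methoxymethoxy)-5-methyl-1-benzofuran-3(2H)-one
Product: 9 tert-butyl{[4,6-bis(methoxymethoxy)-5-methyl-1-benzofuran-3-yl]oxy}dimethylsilane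
Conditions: KHMDS, THF, −78 °C; TBSCl, −78 °C → rt
Reagents that add atoms: tert-butyldimethylsilyl chloride, CC(C)(C)[Si](C)(C)Cl
Why: O-silylation of the potassium enolate is favoured by the hard silyl electrophile and by aromatisation to the benzofuran, and should give the silyl enol ether.

Step 6
Reactants: 9 tert-butyl{[4,6-bis(methoxymethoxy)-5-methyl-1-benzofuran-3-yl]oxy}dimethylsilane
Product: 10 racemic cis-fused tert-butyl{[4,6-bis(methoxymethoxy)-5-methyl-1a,6b-dihydro-1H-cyclopropa[b][1]benzofuran-6b-yl]oxy}dimethylsilane
Conditions: Et2Zn, CH2I2, CH2Cl2, 0 °C → rt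
Reagents that add atoms: diiodomethane, ICI
Why: Simmons–Smith (Furukawa) cyclopropanation should attack the electron-rich enol-ether C2=C3 bond, the only nucleophilic alkene present; cis fusion is the only possible outcome and both new stereocentres are erased in step 7.

Step 7
Reactants: 10 racemic cis-fused tert-butyl{[4,6-bis(methoxymethoxy)-5-methyl-1a,6b-dihydro-1H-cyclopropa[b][1]benzofuran-6b-yl]oxy}dimethylsilane
Product: 12 5,7-bis(methoxymethoxy)-6-methyl-4H-chromen-4-one, via 2-chlorochromanone 11 (not isolated)
Conditions: FeCl3 (2.2 equiv), DMF, 0 °C; then NaOAc, MeOH, 50 °C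
Reagents that add atoms: iron(III) chloride, Cl[Fe](Cl)Cl (chlorine of intermediate 11 only)
Why: Fe(III) oxidises the silyloxycyclopropane by single-electron transfer with loss of silyl chloride to an alkoxy radical at C4, which undergoes β-scission of the strained C2–C4 bond shared by the cyclopropane and the five-membered ring, giving the C4 carbonyl and a ring-enlarged radical at C2; chlorine transfer from a second FeCl3 gives 11, which loses HCl with acetate to the γ-pyrone. The closest known reaction type is the Saegusa–Ito FeCl3 ring expansion of 1-silyloxybicyclo[n.1.0]alkanes to cycloalk-2-enones. No ring is closed by bond formation: the six-membered ring O1–C2–C3–C4–C4a–C8a results from breaking the zero-atom bridge of the bicycle, so that the former cyclopropane CH2 becomes C3. No stereocentre is formed, and the two of racemic 10 are erased. The step needs cleavage of the shared bond and not of the external C4–CH2 bond, which the ring oxygen on C2 should secure (α-oxy secondary radical versus primary radical, plus relief of bicyclic strain); it also needs oxidation of the cyclopropane in preference to the alkoxy-rich arene, for which the easily oxidised silyloxycyclopropane and DMF as moderating ligand are relied on.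

Step 8
Reactants: 12 5,7-bis(methoxymethoxy)-6-methyl-4H-chromen-4-one; 13 (4-methoxyphenyl)boronic acid
Product: 14 (2S)-5,7-bis(methoxymethoxy)-2-(4-methoxyphenyl)-6-methylchroman-4-one
Conditions: [RhCl(C2H4)2]2 (1.5 mol%), chiral bisphosphine of the MeO-F12-BIPHEP type (antipode for Re-face attack, 3.3 mol%), 13 (2 equiv), aq. KOH (10 mol%), toluene/H2O, 20 °C
Reagents that add atoms: none
Why: Rh-catalysed asymmetric 1,4-addition of the arylboronic acid (Hayashi–Miyaura reaction) to the chromenone should set C2 under catalyst control by aryl transfer to the Re face, and the mild, nearly neutral conditions should avoid retro-oxa-Michael opening of the product.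

Step 9
Reactants: 14 (2S)-5,7-bis(methoxymethoxy)-2-(4-methoxyphenyl)-6-methylchroman-4-one
Product: 15 (2S)-5,7-dihydroxy-2-(4-methoxyphenyl)-6-methylchroman-4-one
Conditions: 3 M HCl, MeOH, 45 °C
Reagents that add atoms: none
Why: Acid-catalysed acetal cleavage (transacetalisation to methanol) removes both MOM groups; the methyl ether and, under these mild acidic conditions, the C2 configuration should remain intact.

Step 10
Reactants: 16 2-methylbut-3-en-2-ol
Product: 17 methyl 2-methylbut-3-en-2-yl carbonate
Conditions: n-BuLi, THF, −78 °C; ClCO2Me, −78 °C → rt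
Reagents that add atoms: methyl chloroformate, COC(=O)Cl
Why: Acylation of the lithium alkoxide of the tertiary allylic alcohol with the chloroformate should give the mixed carbonate needed as π-allyl precursor.

Step 11
Reactants: 15 (2S)-5,7-dihydroxy-2-(4-methoxyphenyl)-6-methylchroman-4-one; 17 methyl 2-methylbut-3-en-2-yl carbonate
Product: 18 (2S)-5-hydroxy-2-(4-methoxyphenyl)-6-methyl-7-[(2-methylbut-3-en-2-yl)oxy]chroman-4-one
Conditions: Pd(PPh3)4 (3 mol%), THF, 0 °C → rt
Reagents that add atoms: none
Why: Tsuji–Trost O-allylation: the 1,1-dimethylallyl-palladium cation should be attacked at its tertiary terminus (kinetic control at low temperature) by the more acidic, non-chelated 7-phenoxide, while the 5-OH is held in the hydrogen bond to C4=O.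

Step 12
Reactants: 18 (2S)-5-hydroxy-2-(4-methoxyphenyl)-6-methyl-7-[(2-methylbut-3-en-2-yl)oxy]chroman-4-one
Product: 19 (2S)-5,7-dihydroxy-2-(4-methoxyphenyl)-6-methyl-8-(3-methylbut-2-en-1-yl)chroman-4-one
Conditions: Eu(fod)3 (10 mol%), CHCl3, 60 °C
Reagents that add atoms: none
Why: Aromatic Claisen rearrangement ([3,3]) should deliver the allyl terminus to C8, the only free ortho position of the 7-oxygen (C6 carries methyl), and tautomerisation restores the phenol, turning the 1,1-dimethylallyl ether into the prenyl group under neutral conditions that leave C2 untouched.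

Compound list
1 | 2-methylresorcinol | Cc1c(O)cccc1O | starting material
2 | 1,3-bis(methoxymethoxy)-2-methylbenzene | Cc1c(OCOC)cccc1OCOC | intermediate
3 | 2-[3,5-bis(methoxymethoxy)-4-methylphenyl]-4,4,5,5-tetramethyl-1,3,2-dioxaborolane | Cc1c(OCOC)cc(B2OC(C)(C)C(C)(C)O2)cc1OCOC | intermediate (not isolated)
4 | 3,5-bis(methoxymethoxy)-4-methylphenol | Cc1c(OCOC)cc(O)cc1OCOC | intermediate
5 | 2-bromo-3,5-bis(methoxymethoxy)-4-methylphenol | Cc1c(OCOC)cc(O)c(Br)c1OCOC | intermediate
6 | 2-chloro-N-methoxy-N-methylacetamide | CON(C)C(=O)CCl | starting material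
7 | 2-chloro-1-[6-hydroxy-2,4-bis(methoxymethoxy)-3-methylphenyl]ethan-1-one | O=C(CCl)c1c(O)cc(OCOC)c(C)c1OCOC | intermediate (not isolated)
8 | 4,6-bis(methoxymethoxy)-5-methyl-1-benzofuran-3(2H)-one | O=C1COc2cc(OCOC)c(C)c(OCOC)c12 | intermediate
9 | tert-butyl{[4,6-bis(methoxymethoxy)-5-methyl-1-benzofuran-3-yl]oxy}dimethylsilane | CC(C)(C)[Si](C)(C)Oc1coc2cc(OCOC)c(C)c(OCOC)c12 | intermediate
10 | tert-butyl{[4,6-bis(methoxymethoxy)-5-methyl-1a,6b-dihydro-1H-cyclopropa[b][1]benzofuran-6b-yl]oxy}dimethylsilane (racemic, cis-fused) | CC(C)(C)[Si](C)(C)OC12CC1Oc1cc(OCOC)c(C)c(OCOC)c12 | intermediate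
11 | 2-chloro-5,7-bis(methoxymethoxy)-6-methylchroman-4-one (racemic) | O=C1CC(Cl)Oc2cc(OCOC)c(C)c(OCOC)c12 | intermediate (not isolated)
12 | 5,7-bis(methoxymethoxy)-6-methyl-4H-chromen-4-one | O=c1ccoc2cc(OCOC)c(C)c(OCOC)c12 | intermediate
13 | (4-methoxyphenyl)boronic acid | COc1ccc(B(O)O)cc1 | starting material
14 | (2S)-5,7-bis(methoxymethoxy)-2-(4-methoxyphenyl)-6-methylchroman-4-one | COc1ccc([C@@H]2CC(=O)c3c(OCOC)c(C)c(OCOC)cc3O2)cc1 | intermediate
15 | (2S)-5,7-dihydroxy-2-(4-methoxyphenyl)-6-methylchroman-4-one | COc1ccc([C@@H]2CC(=O)c3c(O)c(C)c(O)cc3O2)cc1 | intermediate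
16 | 2-methylbut-3-en-2-ol | CC(C)(O)C=C | starting material
17 | methyl 2-methylbut-3-en-2-yl carbonate | COC(=O)OC(C)(C)C=C | intermediate
18 | (2S)-5-hydroxy-2-(4-methoxyphenyl)-6-methyl-7-[(2-methylbut-3-en-2-yl)oxy]chroman-4-one | COc1ccc([C@@H]2CC(=O)c3c(O)c(C)c(OC(C)(C)C=C)cc3O2)cc1 | intermediate
19 | (2S)-5,7-dihydroxy-2-(4-methoxyphenyl)-6-methyl-8-(3-methylbut-2-en-1-yl)chroman-4-one | COc1ccc([C@@H]2CC(=O)c3c(O)c(C)c(O)c(CC=C(C)C)c3O2)cc1 | target

Total step count: 12. Longest linear sequence: 11 (steps 1–9, 11 and 12; step 10 is a one-step side branch).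

Steps most likely to fail

Step 7. The Lewis-acidic iron salt may cleave the MOM acetals or chlorinate the electron-rich arene, or the external cyclopropane bond may fragment and return a 2-methylbenzofuranone. The fallback sets out from 9 and comes back at 12. It replaces the radical fragmentation by an ionic one under purely basic conditions: 9 is treated with dibromocarbene (CHBr3, KOt-Bu, pentane, −20 °C → rt) to give the gem-dibromocyclopropane F1. This should open by the cyclopropyl-to-allyl cation rearrangement with loss of silyl bromide, again enlarging the five-membered ring, to the 3-bromochromenone F2. Palladium-catalysed hydrodebromination (Pd(OAc)2, PPh3, HCO2H, Et3N, DMF, 60 °C) should then give 12.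

Step 8. Facial discrimination may be poor or insertion slow on the electron-rich chromenone with its peri-alkoxy group, and the product may open by retro-oxa-Michael reaction under the basic aqueous conditions. The fallback sets out from 12 and comes back at 14; it separates bond formation from stereocontrol. Addition of 13 with an achiral rhodium catalyst ([Rh(OH)(cod)]2, dioxane/H2O, 50 °C) should give the racemic flavanone F3. Kinetic resolution by asymmetric transfer hydrogenation (Cp*Rh(III)–TsDPEN, HCO2H/Et3N, EtOAc, rt; catalyst enantiomer that reduces the (2R)-ketone) should convert the unwanted enantiomer into the cis-(2R,4R)-flavan-4-ol F4. This is removed by chromatography and leaves 14, at the cost of at most half of the material.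

Step 11. Attack at the unsubstituted allyl terminus or equilibration to the linear prenyl ether would lead, after rearrangement, to the wrong side chain, and the transient alkoxide may trigger ring opening and racemisation. The fallback sets out from 15 and comes back at 19, bypassing 18. It is a direct Friedel–Crafts prenylation of 15 with 16 (BF3·OEt2, dioxane, rt) at C8, the only unsubstituted nucleophilic position of ring A. It makes no compound outside the list (F0), and lower conversion and some chroman formation are accepted.

Further compounds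
F1 | step 7 | tert-butyl{[1,1-dibromo-4,6-bis(methoxymethoxy)-5-methyl-1a,6b-dihydro-1H-cyclopropa[b][1]benzofuran-6b-yl]oxy}dimethylsilane (racemic) | CC(C)(C)[Si](C)(C)OC12C(Br)(Br)C1Oc1cc(OCOC)c(C)c(OCOC)c12
F2 | step 7 | 3-bromo-5,7-bis(methoxymethoxy)-6-methyl-4H-chromen-4-one | O=c1c(Br)coc2cc(OCOC)c(C)c(OCOC)c12
F3 | step 8 | racemic 5,7-bis(methoxymethoxy)-2-(4-methoxyphenyl)-6-methylchroman-4-one | COc1ccc(C2CC(=O)c3c(OCOC)c(C)c(OCOC)cc3O2)cc1
F4 | step 8 | (2R,4R)-5,7-bis(methoxymethoxy)-2-(4-methoxyphenyl)-6-methylchroman-4-ol | COc1ccc([C@H]2C[C@@H](O)c3c(OCOC)c(C)c(OCOC)cc3O2)cc1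
F0 | step 11 | none | none
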